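What is left over in Friday's run is where I begin: the part of the starting material that is neither target nor cross product.

| setting | Friday's | zeta | epsilon |
|---|---|---|---|
| starting material | 0.33 M | 0.33 M | 0.33 M |
| second substrate | 0.49 M | 0.330 M | 0.330 M |
| gas | 160 mM (held) | 160 mM (held) | 160 mM (held) |
| temperature | 0 °C | 0 °C | −25 °C |
| remark | run made earlier |  |  |
| time |  | 20 d | 20 d |

Friday's run (percent of the starting material charged)

| time / h | target / % | cross product / % |
|---|---|---|
| 4.00 | 2 | 21 |
| 6.00 | 0 | 28 |
| 8.00 | 7 | 34 |
| 15.0 | 8 | 51 |
| 20.0 | 7 | 58 |
| 30.0 | 11 | 66 |
| 50.0 | 8 | 80 |

(standard deviation of a reading: 2 percentage points)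

- the numbers in the tables scatter with a standard deviation of 2 percentage points
- at the start none of the gas is in solution
- the earlier runs do not show what temperature does; that part of a forecast is a guess

- the flask that comes out highest in share of target in all that became target or cross product, or "all alike" when all lie within 1.5 percentage points (zeta / epsilon / all alike)
- share of target in all that became target or cross product, zeta
- share of target in all that became target or cross product, epsilon

I follow one molecule of starting material. Late on Friday target stands near 11 % and 8 % while cross product climbs from 66 % to 80 %, so I treat target as a waiting room that a molecule can leave again. Pooling those last two readings, target divided by leftover starting material is 0.543. I call this the holding ratio H, an apparent equilibrium ratio, and it carries the scatter of the readings. With A the starting material left and X the cross product, I use target = H·A only late, once target has caught up, and the share of target is then H·A divided by H·A plus X. Early on this does not hold: at 4.00 h on Friday 77.0 % of the starting material is left, yet target reads 2 %.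

Now the settings, one at a time. Once target has caught up, more time makes more cross product and shrinks A, and target drains with it. Less second substrate slows the cross step. From the first reading I take its rate constant k as 0.120 /M/h. With equal charges c, the part still free or waiting falls to one over (one plus k·c·t divided by one plus H). For zeta that is 7.49 % at 20 d, which gives a share of 2.77 %. Cold is a guess: I slow the cross step by a factor of 10 and keep H. Epsilon then keeps 44.7 % and shows 22.2 %, so I commit to epsilon as higher than zeta.

The forecast differs: it names zeta, with 20 % for zeta and 15 % for epsilon, on the ground of “gas competing against the second substrate for starting material”.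

The flask gives epsilon as highest, at 38.1 % against 6.07 % for zeta.

    starting material + second substrate → cross product (k = 0.130 /M/h, Ea = 79.0 kJ/mol)
    starting material + coupling partner ⇌ target (K = 3.30 /M, k = 0.730 /M/h, Ea = 57.0 kJ/mol, ΔH = 8.00 kJ/mol)
    coupling partner → decomposed reagent (k = 0.00200 /h, Ea = 98.0 kJ/mol)
    gas ⇌ coupling partner, rate k4*(csat - [coupling partner]) (kL = 0.0440 /h)
    second substrate + coupling partner → second product (k = 0.0260 /M/h, Ea = 64.0 kJ/mol)
    (constants at 0 °C)

At 20.0 d zeta keeps 10.7 % of its starting material and epsilon 50.2 %. H times zeta's leftover gives 5.81 % of target, and zeta holds 5.42 %. The neighbour with 0.083 M of second substrate, also at 0 °C, keeps 50.7 %, so H gives 27.5 %; it holds 25.6 % of target, a share of 51.9 %.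

The data were generated by integration for an exercise, noise included.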